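The percentage of a charge converted in a fixed time cannot depend on the size of that charge if the reaction is first order, yet alpha and gamma, with the same Jb, Jc and Jd, gave different percentages.

| flask | Ja | Jb | Jc | Jd | remark | time |
|---|---|---|---|---|---|---|
| alpha | 4.6 mM | 97.5 mM | 31.2 mM | 19.5 mM | run made earlier |  |
| gamma | 450 mM | 97.5 mM | 31.2 mM | 19.5 mM | run made earlier |  |
| dawn | 4.0 mM | 97.5 mM | 31.2 mM | 19.5 mM |  | 5.0 h |
| noon | 12 mM | 97.5 mM | 31.2 mM | 19.5 mM |  | 5.0 h |
| midnight | 40 mM | 97.5 mM | 31.2 mM | 19.5 mM |  | 5.0 h |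
| spring | 120 mM | 97.5 mM | 31.2 mM | 19.5 mM |  | 5.0 h |
| winter | 400 mM | 97.5 mM | 31.2 mM | 19.5 mM |  | 5.0 h |

| run | time / h | Jf / % | Ja / % |
|---|---|---|---|
| alpha | 0.833 | 13.9 | 85.8 |
| alpha | 2.00 | 28.5 | 71.3 |
| alpha | 2.50 | 34.3 | 65.8 |
| alpha | 4.00 | 48.4 | 52.3 |
| gamma | 0.833 | 7.8 | 92.2 |
| gamma | 2.00 | 10.7 | 89.1 |
| gamma | 2.50 | 10.6 | 88.4 |
| gamma | 4.00 | 12.4 | 87.3 |

(scatter of a reading: 0.3 percentage points)

- the numbers in the tables scatter by 0.3 percentage points (one standard deviation)
- "hardly changes" means that all values lie within two and a half points (for a concentration: within two and a half percent of the largest)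

- amount of Jf at the end, in percent of the Ja charged for dawn, noon, midnight, spring, winter, in this order
- how that number moves from the first to the last of them (falls all the way / falls, then rises / rises all the way / rises, then falls / hardly changes)

I took the first-order case as the zero of my scale. In alpha, Jb stood far above Ja, so I read it as pseudo-first-order. The 52.3 % of Ja left at 4.00 h gives 0.162 h⁻¹, which means 55.5 % at 5.0 h for a flask on that line, whatever its charge.

Then I ran gamma in slow motion. Up to 0.833 h, Jf came at 42.1 mM h⁻¹ on average. Between 2.00 h and 4.00 h the readings put it at 3.83 mM h⁻¹, about ten times slower, much as a burst gives way to a slow phase. Gamma still held 87.3 % of its Ja, far more in mM than the Jf made, so the slowing was not a want of Ja. At 4.00 h gamma stood at 55.8 mM of Jf. I call this reading the reach, the Jf in mM that gamma had made once its rate had fallen to that slow phase. Alpha had made 2.23 mM by 4.00 h, far below the reach.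

So I reckoned two ends. Dawn, needing 2.22 mM to stay on the line, lies far under the reach and should give 55.5 %. Winter should give the reach over its charge, 14.0 %, far below the line. I expected noon, midnight and spring under the lesser of the two figures, which for spring is 46.5 %, and I committed to a fall all the way.

The forecast gave 56 %, 52 %, 43 %, 32 % and 14 %, falls all the way, with the remark “something is used up or inhibits as Jf accumulates”.

The flask gave 55.7 %, 53.5 %, 46.4 %, 31.8 % and 14.5 %: falls all the way.

    Ja + Jb → Je + Jf (k = 2.10 M⁻¹ h⁻¹)
    Jb + Je ⇌ Jg, settled at all times (K = 630 M⁻¹)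
    Je + Jc ⇌ Jh (K = 6100 M⁻¹, k = 110 M⁻¹ h⁻¹)
    Jb + Jd → Jj (k = 23.0 M⁻¹ h⁻¹)

Winter ended with 85.5 % of its Ja still there, while Jb stood at 3.44 % of its own charge. Its 14.5 % is 58.0 mM of Jf, close to the reach of 55.8 mM. For spring the reach gave 46.5 %, and the spring flask gave 31.8 %, which is 38.2 mM of Jf.

All runs were computed on assumed constants, noise included.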